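## Structural features

The target, 4-(4-hydroxybenzyl)-2-{2-[3-hydroxy-2,6-bis(4-hydroxybenzyl)-5-methoxyphenyl]ethyl}phenol, is built from five benzene rings and has no stereocentre, so no configuration has to be set. Ring A is pentasubstituted: C1 carries the CH2CH2 bridge, C2 and C6 carry 4-hydroxybenzyl groups, C3 carries OH, C5 carries OMe and only C4 keeps a hydrogen. Ring B is joined to the bridge at C1, has its hydroxyl at C2 and a 4-hydroxybenzyl group at C5, para to that hydroxyl. Rings C, D and E are the three 4-hydroxyphenyl rings, each joined through a single methylene, so every inter-ring link is a non-functional sp3 carbon. The fragile elements are the five electron-rich phenols (one must stay differentiated from the methyl ether), the para-hydroxy diarylmethane units, which oxidise or ionise towards quinone methides, and the nucleophilic C4–H of ring A. The real difficulty is the contiguous benzyl/ethylene/benzyl array on ring A, together with the regiodefined 1,2,4-pattern of ring B, in a molecule with no polar handle on any linking carbon. The key step exploits ring B: its C2–OH is ortho to the bridge-bearing C1 and para to C5, which bears the benzylic carbon. That is the pattern left when a 4-alkyl-1-methoxy-3-silyloxydiene adds to an aryl ethynyl ketone and the adduct aromatises, forming the ring B bonds C1–C6 and C4–C5.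

## Logic of the disconnections

**21 to 20.** The four O–CH2Ph bonds are cut. Four of the five phenols are carried as benzyl ethers so that one neutral hydrogenolysis ends the synthesis and the methyl ether stays distinct. The forward step must not touch the diarylmethane C–C bonds; nothing else in 20 is reducible.

**20 to 18.** The ring B benzylic CH2 is traced back to a C=O group. The carbonyl is what activates the dienophile in the ring-forming step. The forward deoxygenation must spare four benzyl ethers; the free para-hydroxyl of 18 makes ionisation at this carbon unusually easy.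

**18 to 13 and 16.** Ring B is opened at C1–C6 and C4–C5, a retro-[4+2] after formal return of methanol. This removes ring B, its substitution pattern and the A–B connection in one operation. The ring A aryl group of 13 sits on C6 of the diene, two methylene groups away from the reacting terminus C4, and those two CH2 groups become the bridge. The forward step needs full regiocontrol, a (3Z) silyl enol ether and exclusion of moisture and Lewis acids.

**13 to 12.** The O–Si bond is cut. 12 has one enolisable position, so only the enol ether geometry is at issue. The trimethylsilyl group is kept because the acidic work-up of the cycloaddition removes it and frees the ring B hydroxyl directly; the cost is that 13 must be used without purification.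

**12 to 11.** The C1–OMe bond is cut (conjugate addition of methanol to an ynone). The other way to 12, making its C4–C5 bond by alkylating a methyl ketone enolate with a 2-arylethyl halide, was set aside. A primary halide beta to a doubly ortho-substituted ring would eliminate to the styrene, and such enolates alkylate poorly with unactivated halides. The forward step must stop at mono-addition and give the (E) enol ether.

**11 to 9 and 10.** The acyl–alkynyl bond is cut, which reduces the problem to a 4-arylbutanoic acid derivative and a commercial C2 nucleophile. The forward step must avoid over-addition and keep the released amine from adding to the ynone.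

**9 to 8.** Functional group interchange, amide to ethyl ester. The ester is the form that survives bromination and cross-coupling.

**8 to 5 and 6 (through 7).** Both aryl–CH2 bonds to the two identical benzyl arms are cut, so one double coupling installs both. The coupling is placed on an ester and not on a ring A aldehyde, because a benzylic zinc reagent adds to a formyl group. The forward step needs a catalyst that tolerates a bromide flanked on both sides.

**5 to 4.** Two C–Br bonds are cut. The forward step relies on the innate preference of a 5-alkylresorcinol diether for substitution at the two positions next to the alkyl chain.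

**4 to 2 and 3.** The aryl–CH2 bond of the chain is cut. The four-carbon chain comes as a purchased organozinc ester and supplies both bridge carbons and the future C1 and C2 of ring B. The coupling is done while the ring is still unhindered.

**2 to 1.** The O–benzyl bond is cut; simple protection.

**16 to 15 to 14 and 10.** An oxidation level change, then the bond between the carbinol carbon and the alkyne is cut. This gives two steps from two commercial materials.

## Other disconnections considered

**Alternative 1:** The cut is the bond between the bridge carbon next to ring B and the ortho carbon of ring B. In the forward sense the hindered methyl ketone A1 is condensed with the O-arylhydroxylamine A2 to the oxime ether A3. Acid then tautomerises A3 to the N-aryloxy enamine, a [3,3] shift forms the C–C bond, and cyclisation with loss of ammonia gives the benzofuran A4.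
- In favour: ring B is bought as an aromatic ring, and the para-substituted aryloxy group has only one kind of ortho position, so regiochemistry is as certain as in the chosen plan. On that point the alternative is its equal.
- Against: A1 is an acetophenone with both ortho positions benzylated, so oxime ether formation at its shielded carbonyl is doubtful. The rearrangement also needs strong acid in the presence of five benzyl ethers and an electron-rich ring.
- Against: A4 is at the wrong oxidation level. The furan C2=C3 bond, attached to a doubly ortho-substituted aryl group, must be hydrogenated and the benzylic C2–O bond then cleaved to reveal the bridge and the phenol.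
- Comparison: if that reduction could be merged with the final debenzylation, the alternative would need one step after its key step against two for the chosen plan, and would be the better on that count. The chosen plan is preferred because 18 needs only deoxygenation of an easily ionised para-hydroxy ketone. The routes to A1 and to 13 are of similar length.

**Alternative 2:** The cut is six ring bonds, two in each of rings C, D and E. In the forward sense the tris(ethynyl ketone) A5 reacts with three equivalents of Danishefsky's diene A6, and acid work-up aromatises the three new rings to the tris(4-hydroxybenzoyl) compound A7.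
- In favour: the mechanism is the same cycloaddition–aromatisation as in the chosen plan, so it is the equal there. It is the better in one respect: the labile diene A6 is a cheap commercial reagent used in excess, whereas 13 is a late, precious and moisture-sensitive intermediate. With an unsubstituted diene terminus there is also no regiochemical question.
- Against: A5 carries three terminal ynones, two of them flanking the bridge on ring A. It would be hindered there and prone to oligomerisation, and three cycloadditions must all go to completion.
- Against: the A–B bibenzyl and the 1,2,4-pattern of ring B still have to be made separately, followed by three acylations. In the chosen plan the key step delivers the A–B connection and the ring B pattern in one operation.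
- Comparison: the three ketones of A7 would fall in one ionic hydrogenation and only two benzyl ethers remain, so the endgame is equal in step count. The overall sequence is expected to be longer.

**Alternative 3:** The cut is the three CH2–aryl bonds to rings C, D and E. In the forward sense the tris(benzylic methyl carbonate) A8 is coupled under palladium catalysis with three equivalents of the boronic acid A9 to give the pentabenzyl ether A10. No ring closes.
- In favour: this is the most convergent plan. All five rings are bought as aromatics, no redox adjustment follows, and a single hydrogenolysis of A10 gives the target. In step count after the key step (one against two) and probably in overall length it is the better of the two.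
- Against: A8 needs a bibenzyl core with three oxygenated benzylic carbons. The two on ring A flank the bridge and are ortho and para to alkoxy groups, so those carbonates ionise very readily and invite solvolysis and self-alkylation of the electron-rich ring.
- Against: three couplings at crowded sites must all be complete, and partial coupling gives mixtures that are hard to separate. The A–B bond and the ring B pattern again need their own solution.
- Comparison: mechanistically, ionisation of electron-rich benzylic carbonates to benzylpalladium species is well matched to the substrate, which makes the alternative the equal of the chosen plan. The chosen plan is kept because it derives the ring B pattern from the mechanism of ring construction instead of from a polyfunctional core.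

Key step: step 11

Assumption: 1 and the THF solution of 3 are taken as purchasable, and the soft enolisation of 12 is taken to give mainly the (3Z) isomer of 13. Any (3E) isomer would react more slowly and converge on the same aromatic product.

Abbreviation used in names: ArA = 3-(benzyloxy)-2,6-bis[4-(benzyloxy)benzyl]-5-methoxyphenyl.

## Route

Step 1
Reactants: 1 3-bromo-5-methoxyphenol
Product: 2 1-(benzyloxy)-3-bromo-5-methoxybenzene
Conditions: BnBr, K2CO3, DMF, 25 °C
Reagents that add atoms: benzyl bromide, BrCc1ccccc1
Why: Williamson ether synthesis; the phenoxide displaces bromide from the benzylic halide, and a benzyl ether matches the other three so that all fall in the last step.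

Step 2
Reactants: 2 1-(benzyloxy)-3-bromo-5-methoxybenzene; 3 (4-ethoxy-4-oxobutyl)zinc bromide (0.5 M in THF)
Product: 4 ethyl 4-[3-(benzyloxy)-5-methoxyphenyl]butanoate
Conditions: Pd(OAc)2 (2 mol %), SPhos (4 mol %), THF, 25 → 50 °C
Reagents that add atoms: none
Why: Negishi coupling of a primary alkylzinc halide with an unhindered aryl bromide; the organozinc tolerates its own ester, and the bulky biarylphosphine makes reductive elimination faster than beta-hydride elimination.

Step 3
Reactants: 4 ethyl 4-[3-(benzyloxy)-5-methoxyphenyl]butanoate
Product: 5 ethyl 4-[3-(benzyloxy)-2,6-dibromo-5-methoxyphenyl]butanoate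
Conditions: NBS (2.05 equiv), MeCN, 0 → 25 °C, dark
Reagents that add atoms: N-bromosuccinimide, O=C1CCC(=O)N1Br
Why: Electrophilic aromatic bromination; the two positions beside the chain are each para to one alkoxy group and ortho to the other and are less shielded than C4 between the two alkoxy groups, the order known for 5-alkylresorcinol diethers. The stoichiometry stops at the dibromide, and a polar solvent in the dark suppresses benzylic radical bromination.

Step 4
Reactants: 5 ethyl 4-[3-(benzyloxy)-2,6-dibromo-5-methoxyphenyl]butanoate; 6 4-(benzyloxy)benzyl chloride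
Product: 8 ethyl 4-(ArA)butanoate, via [4-(benzyloxy)benzyl]zinc chloride 7 (not isolated)
Conditions: 6 (3 equiv), Zn dust, LiCl, THF, 25 °C; then 5, Pd(OAc)2 (5 mol %), SPhos (10 mol %), THF, 60 °C
Reagents that add atoms: none
Why: LiCl-assisted zinc insertion into the benzylic chloride, then a twofold Negishi benzylation; the benzylic zinc reagent has no beta-hydrogen and leaves the ester untouched (a formyl group would not survive it), and SPhos-ligated palladium is a standard catalyst for doubly ortho-substituted aryl bromides.

Step 5
Reactants: 8 ethyl 4-(ArA)butanoate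
Product: 9 4-(ArA)-N-methoxy-N-methylbutanamide
Conditions: MeNHOMe·HCl, iPrMgCl, THF, −20 → 0 °C
Reagents that add atoms: N,O-dimethylhydroxylamine hydrochloride, CNOC.Cl
Why: Weinreb amide formation by aminolysis of the ester with the chloromagnesium amide generated in the flask; aryl ethers and diarylmethanes are inert to the Grignard base at this temperature.

Step 6
Reactants: 9 4-(ArA)-N-methoxy-N-methylbutanamide; 10 ethynylmagnesium bromide (0.5 M in THF)
Product: 11 6-(ArA)hex-1-yn-3-one
Conditions: 10 (3 equiv), THF, 0 → 25 °C; poured into cold 1 M HCl
Reagents that add atoms: none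
Why: Weinreb ketone synthesis; the chelated tetrahedral intermediate prevents a second addition, and the inverse acidic quench protonates the released amine before it can add to the ynone.

Step 7
Reactants: 11 6-(ArA)hex-1-yn-3-one
Product: 12 (E)-6-(ArA)-1-methoxyhex-1-en-3-one
Conditions: MeOH (5 equiv), DABCO (10 mol %), CH2Cl2, 25 °C
Reagents that add atoms: methanol, CO
Why: Amine-catalysed oxa-Michael addition of methanol to a terminal ynone; the (E) beta-methoxy enone is the thermodynamic product, and catalytic base with limited methanol stops before acetal formation.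

Step 8
Reactants: 12 (E)-6-(ArA)-1-methoxyhex-1-en-3-one
Product: 13 (1E,3Z)-6-(ArA)-1-methoxy-3-(trimethylsilyloxy)hexa-1,3-diene
Conditions: TMSOTf (1.3 equiv), Et3N (2 equiv), toluene, 0 °C; toluene layer separated under argon, volatiles removed in vacuo, used at once
Reagents that add atoms: trimethylsilyl trifluoromethanesulfonate, C[Si](C)(C)OS(=O)(=O)C(F)(F)F
Why: Soft enolisation and O-silylation at C4, the only enolisable position; the (3Z) enol ether with the chain trans to the vinyl group minimises allylic strain. The ammonium triflate separates from toluene, and stripping the amine avoids base-induced oligomerisation of the ynone in the next step.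

Step 9
Reactants: 14 4-(benzyloxy)benzaldehyde; 10 ethynylmagnesium bromide (0.5 M in THF)
Product: 15 1-[4-(benzyloxy)phenyl]prop-2-yn-1-ol (racemic)
Conditions: THF, 0 °C; aq. NH4Cl
Reagents that add atoms: none
Why: Grignard addition of an acetylide to an aromatic aldehyde; the new stereocentre forms as the racemate and is removed in the next step.

Step 10
Reactants: 15 1-[4-(benzyloxy)phenyl]prop-2-yn-1-ol
Product: 16 1-[4-(benzyloxy)phenyl]prop-2-yn-1-one
Conditions: MnO2 (10 equiv), CH2Cl2, 25 °C
Reagents that add atoms: none
Why: Oxidation of a benzylic and propargylic alcohol with activated MnO2, neutral conditions that leave the terminal ynone intact.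

Step 11
Reactants: 13 (1E,3Z)-6-(ArA)-1-methoxy-3-(trimethylsilyloxy)hexa-1,3-diene; 16 1-[4-(benzyloxy)phenyl]prop-2-yn-1-one
Product: 18 [4-(benzyloxy)phenyl]{3-[2-(ArA)ethyl]-4-hydroxyphenyl}methanone, via cis-cycloadduct 17 (not isolated)
Conditions: 16 (1.5 equiv), toluene, 70 °C, argon; then 1 M HCl, THF, 25 °C
Reagents that add atoms: none
Why: Thermal Diels–Alder reaction of normal electron demand between an electron-rich 1-methoxy-3-silyloxydiene and an ynone, followed by aromatisation; the closest known reaction is the addition of 4-substituted Danishefsky-type dienes to alkynyl ketones, which gives ortho-alkyl para-acylphenols. The largest HOMO coefficient of 13 lies at C4, the chain-bearing terminus, and the largest LUMO coefficient of 16 at its terminal alkyne carbon, so the bond from C4 to that carbon leads and the bond from C1 (OMe) to the acyl-bearing carbon follows; the 1-methoxy and 3-silyloxy donors direct in the same sense. Ring B closes in this one suprafacial [4+2] event as a six-membered carbocycle, through the new sigma bonds C1–C6 and C4–C5 of ring B. The two sp3 centres of 17 arise cis because both diene substituents point outward, and both are erased on aromatisation, so no stereocentre has to be controlled. Acid then hydrolyses the silyl enol ether, the beta-methoxy ketone loses methanol and the dienone tautomerises to the phenol. The selectivity needed is regiochemical and is secured by the matched polarity of the partners; reaction at C≡C and not at C=O follows from the absence of a Lewis acid, and the (3Z) geometry keeps the chain clear of the dienophile in the s-cis conformer.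

Step 12
Reactants: 18 [4-(benzyloxy)phenyl]{3-[2-(ArA)ethyl]-4-hydroxyphenyl}methanone
Product: 20 4-[4-(benzyloxy)benzyl]-2-[2-(ArA)ethyl]phenol, via diarylcarbinol 19 (not isolated)
Conditions: Et3SiH (4 equiv), TFA (10 equiv), CH2Cl2, 0 → 25 °C
Reagents that add atoms: none
Why: Ionic hydrogenation; hydride transfer to the protonated ketone gives carbinol 19, which ionises to a benzhydryl cation stabilised by the para-hydroxy and para-benzyloxy groups (a protonated para-quinone methide) and takes a second hydride. Excess silane in dilute acid outruns Friedel–Crafts capture and leaves the aryl benzyl ethers in place.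

Step 13
Reactants: 20 4-[4-(benzyloxy)benzyl]-2-[2-(ArA)ethyl]phenol
Product: 21 4-(4-hydroxybenzyl)-2-{2-[3-hydroxy-2,6-bis(4-hydroxybenzyl)-5-methoxyphenyl]ethyl}phenol (CNP0134121.0)
Conditions: H2 (1 atm), 10% Pd/C, EtOAc/MeOH, 25 °C
Reagents that add atoms: none
Why: Catalytic hydrogenolysis of four aryl benzyl ethers under neutral conditions; the methyl ether, the diarylmethane C–C bonds and the arenes are not affected.

## Compound list

1 | 3-bromo-5-methoxyphenol | COc1cc(O)cc(Br)c1 | starting material
2 | 1-(benzyloxy)-3-bromo-5-methoxybenzene | COc1cc(Br)cc(OCc2ccccc2)c1 | intermediate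
3 | (4-ethoxy-4-oxobutyl)zinc bromide | CCOC(=O)CCC[Zn]Br | starting material
4 | ethyl 4-[3-(benzyloxy)-5-methoxyphenyl]butanoate | CCOC(=O)CCCc1cc(OC)cc(OCc2ccccc2)c1 | intermediate
5 | ethyl 4-[3-(benzyloxy)-2,6-dibromo-5-methoxyphenyl]butanoate | CCOC(=O)CCCc1c(Br)c(OC)cc(OCc2ccccc2)c1Br | intermediate
6 | 4-(benzyloxy)benzyl chloride | ClCc1ccc(OCc2ccccc2)cc1 | starting material
7 | [4-(benzyloxy)benzyl]zinc chloride | Cl[Zn]Cc1ccc(OCc2ccccc2)cc1 | intermediate
8 | ethyl 4-{3-(benzyloxy)-2,6-bis[4-(benzyloxy)benzyl]-5-methoxyphenyl}butanoate | CCOC(=O)CCCc1c(Cc2ccc(OCc3ccccc3)cc2)c(OC)cc(OCc2ccccc2)c1Cc1ccc(OCc2ccccc2)cc1 | intermediate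
9 | 4-{3-(benzyloxy)-2,6-bis[4-(benzyloxy)benzyl]-5-methoxyphenyl}-N-methoxy-N-methylbutanamide | CON(C)C(=O)CCCc1c(Cc2ccc(OCc3ccccc3)cc2)c(OC)cc(OCc2ccccc2)c1Cc1ccc(OCc2ccccc2)cc1 | intermediate
10 | ethynylmagnesium bromide | C#C[Mg]Br | starting material
11 | 6-{3-(benzyloxy)-2,6-bis[4-(benzyloxy)benzyl]-5-methoxyphenyl}hex-1-yn-3-one | C#CC(=O)CCCc1c(Cc2ccc(OCc3ccccc3)cc2)c(OC)cc(OCc2ccccc2)c1Cc1ccc(OCc2ccccc2)cc1 | intermediate
12 | (E)-6-{3-(benzyloxy)-2,6-bis[4-(benzyloxy)benzyl]-5-methoxyphenyl}-1-methoxyhex-1-en-3-one | CO/C=C/C(=O)CCCc1c(Cc2ccc(OCc3ccccc3)cc2)c(OC)cc(OCc2ccccc2)c1Cc1ccc(OCc2ccccc2)cc1 | intermediate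
13 | (1E,3Z)-6-{3-(benzyloxy)-2,6-bis[4-(benzyloxy)benzyl]-5-methoxyphenyl}-1-methoxy-3-(trimethylsilyloxy)hexa-1,3-diene | CO/C=C/C(O[Si](C)(C)C)=C/CCc1c(Cc2ccc(OCc3ccccc3)cc2)c(OC)cc(OCc2ccccc2)c1Cc1ccc(OCc2ccccc2)cc1 | intermediate
14 | 4-(benzyloxy)benzaldehyde | O=Cc1ccc(OCc2ccccc2)cc1 | starting material
15 | 1-[4-(benzyloxy)phenyl]prop-2-yn-1-ol (racemic) | C#CC(O)c1ccc(OCc2ccccc2)cc1 | intermediate
16 | 1-[4-(benzyloxy)phenyl]prop-2-yn-1-one | C#CC(=O)c1ccc(OCc2ccccc2)cc1 | intermediate
17 | [4-(benzyloxy)phenyl][cis-3-(2-{3-(benzyloxy)-2,6-bis[4-(benzyloxy)benzyl]-5-methoxyphenyl}ethyl)-6-methoxy-4-(trimethylsilyloxy)cyclohexa-1,4-dien-1-yl]methanone (racemic, one enantiomer drawn) | CO[C@H]1C=C(O[Si](C)(C)C)[C@@H](CCc2c(Cc3ccc(OCc4ccccc4)cc3)c(OC)cc(OCc3ccccc3)c2Cc2ccc(OCc3ccccc3)cc2)C=C1C(=O)c1ccc(OCc2ccccc2)cc1 | intermediate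
18 | [4-(benzyloxy)phenyl]{3-[2-(3-(benzyloxy)-2,6-bis[4-(benzyloxy)benzyl]-5-methoxyphenyl)ethyl]-4-hydroxyphenyl}methanone | COc1cc(OCc2ccccc2)c(Cc2ccc(OCc3ccccc3)cc2)c(CCc2cc(C(=O)c3ccc(OCc4ccccc4)cc3)ccc2O)c1Cc1ccc(OCc2ccccc2)cc1 | intermediate
19 | 4-{[4-(benzyloxy)phenyl](hydroxy)methyl}-2-[2-(3-(benzyloxy)-2,6-bis[4-(benzyloxy)benzyl]-5-methoxyphenyl)ethyl]phenol (racemic) | COc1cc(OCc2ccccc2)c(Cc2ccc(OCc3ccccc3)cc2)c(CCc2cc(C(O)c3ccc(OCc4ccccc4)cc3)ccc2O)c1Cc1ccc(OCc2ccccc2)cc1 | intermediate
20 | 4-[4-(benzyloxy)benzyl]-2-[2-(3-(benzyloxy)-2,6-bis[4-(benzyloxy)benzyl]-5-methoxyphenyl)ethyl]phenol | COc1cc(OCc2ccccc2)c(Cc2ccc(OCc3ccccc3)cc2)c(CCc2cc(Cc3ccc(OCc4ccccc4)cc3)ccc2O)c1Cc1ccc(OCc2ccccc2)cc1 | intermediate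
21 | 4-(4-hydroxybenzyl)-2-{2-[3-hydroxy-2,6-bis(4-hydroxybenzyl)-5-methoxyphenyl]ethyl}phenol (CNP0134121.0) | COc1cc(O)c(Cc2ccc(O)cc2)c(CCc2cc(Cc3ccc(O)cc3)ccc2O)c1Cc1ccc(O)cc1 | target

## Step count and least certain steps

Total step count: 13. Longest linear sequence: 11 (steps 1 to 8 and 11 to 13); steps 9 and 10 form the short side branch to 16.

For step 11, the key step, three processes are the most likely to go wrong:
- loss of the trimethylsilyl enol ether by adventitious hydrolysis before cycloaddition, which returns 12;
- a slow cycloaddition of the 4-substituted diene, which gives the ynone time to oligomerise;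
- a stepwise Michael-type addition that stops at an open-chain adduct.

The fallback changes the diene class to a far more reactive and more robust 1-amino-3-silyloxydiene. It sets out from 11. Dimethylamine in THF should add to the ynone to give (E)-6-(ArA)-1-(dimethylamino)hex-1-en-3-one F1. Deprotonation with KN(SiMe3)2 and trapping with tert-butyldimethylsilyl chloride at −78 °C should give (1E,3Z)-3-(tert-butyldimethylsilyloxy)-6-(ArA)-1-(dimethylamino)hexa-1,3-diene F2, which can be handled and stored. F2 should combine with 16 at room temperature to the cis amino cycloadduct F3, and aqueous HF in acetonitrile should then expel dimethylamine and the silyl group. The fallback comes back to the route at 18.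

For step 4, the likely failures are Wurtz-type homocoupling of the electron-rich benzylic chloride during zinc insertion and a stalled second coupling with protodebromination at the remaining hindered C–Br bond. The fallback replaces the organozinc made in the flask by an isolated boron nucleophile, so that reagent formation is separated from the coupling and the coupling can be forced. It sets out from 6, which is converted (Mg, B(OMe)3, then aqueous KHF2) into potassium [4-(benzyloxy)benzyl]trifluoroborate F4. A twofold Suzuki–Miyaura coupling of F4 with 5 (Pd(OAc)2, RuPhos, K2CO3, toluene/water, 95 °C) comes back to the route at 8.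

For step 6, the likely failure is conjugate addition of the released N,O-dimethylhydroxylamine to the terminal ynone during quench, giving a beta-amino enone instead of 11. The fallback replaces the acyl substitution by an addition–oxidation sequence. It sets out from 8, which is reduced with iBu2AlH at −78 °C to 4-(ArA)butanal F5. Addition of 10 gives racemic 6-(ArA)hex-1-yn-3-ol F6, and oxidation with Dess–Martin periodinane comes back to the route at 11.

For step 12, the likely failures are acid-induced loss or migration of benzyl groups and capture of the benzhydryl cation by the nucleophilic C4–H of ring A or by a phenol ring, which would give dimers. The fallback replaces the ionic hydrogenation by catalytic hydrogenolysis. It sets out from 18, which NaBH4 in THF/MeOH reduces to the carbinol 19, now isolated. Hydrogenation of 19 over 10% Pd/C in EtOAc/AcOH should cleave the benzhydrylic C–O bond together with the four benzyl ethers and comes back to the route at 21. This fallback makes no compound outside the compound list (entry F0).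

## Further compounds

F1 | step 11 | (E)-6-{3-(benzyloxy)-2,6-bis[4-(benzyloxy)benzyl]-5-methoxyphenyl}-1-(dimethylamino)hex-1-en-3-one | CN(C)/C=C/C(=O)CCCc1c(Cc2ccc(OCc3ccccc3)cc2)c(OC)cc(OCc2ccccc2)c1Cc1ccc(OCc2ccccc2)cc1
F2 | step 11 | (1E,3Z)-3-(tert-butyldimethylsilyloxy)-6-{3-(benzyloxy)-2,6-bis[4-(benzyloxy)benzyl]-5-methoxyphenyl}-1-(dimethylamino)hexa-1,3-diene | CN(C)/C=C/C(O[Si](C)(C)C(C)(C)C)=C/CCc1c(Cc2ccc(OCc3ccccc3)cc2)c(OC)cc(OCc2ccccc2)c1Cc1ccc(OCc2ccccc2)cc1
F3 | step 11 | [4-(benzyloxy)phenyl][cis-3-(2-{3-(benzyloxy)-2,6-bis[4-(benzyloxy)benzyl]-5-methoxyphenyl}ethyl)-4-(tert-butyldimethylsilyloxy)-6-(dimethylamino)cyclohexa-1,4-dien-1-yl]methanone (racemic, one enantiomer drawn) | CN(C)[C@H]1C=C(O[Si](C)(C)C(C)(C)C)[C@@H](CCc2c(Cc3ccc(OCc4ccccc4)cc3)c(OC)cc(OCc3ccccc3)c2Cc2ccc(OCc3ccccc3)cc2)C=C1C(=O)c1ccc(OCc2ccccc2)cc1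
F4 | step 4 | potassium [4-(benzyloxy)benzyl]trifluoroborate | [K+].F[B-](F)(F)Cc1ccc(OCc2ccccc2)cc1
F5 | step 6 | 4-{3-(benzyloxy)-2,6-bis[4-(benzyloxy)benzyl]-5-methoxyphenyl}butanal | O=CCCCc1c(Cc2ccc(OCc3ccccc3)cc2)c(OC)cc(OCc2ccccc2)c1Cc1ccc(OCc2ccccc2)cc1
F6 | step 6 | 6-{3-(benzyloxy)-2,6-bis[4-(benzyloxy)benzyl]-5-methoxyphenyl}hex-1-yn-3-ol (racemic) | C#CC(O)CCCc1c(Cc2ccc(OCc3ccccc3)cc2)c(OC)cc(OCc2ccccc2)c1Cc1ccc(OCc2ccccc2)cc1
F0 | step 12 | none | none
A1 | alternative 1 | 1-{3-(benzyloxy)-2,6-bis[4-(benzyloxy)benzyl]-5-methoxyphenyl}ethan-1-one | CC(=O)c1c(Cc2ccc(OCc3ccccc3)cc2)c(OC)cc(OCc2ccccc2)c1Cc1ccc(OCc2ccccc2)cc1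
A2 | alternative 1 | O-{4-[4-(benzyloxy)benzyl]phenyl}hydroxylamine | NOc1ccc(Cc2ccc(OCc3ccccc3)cc2)cc1
A3 | alternative 1 | 1-{3-(benzyloxy)-2,6-bis[4-(benzyloxy)benzyl]-5-methoxyphenyl}ethan-1-one O-{4-[4-(benzyloxy)benzyl]phenyl}oxime (C=N geometry not defined) | CC(=NOc1ccc(Cc2ccc(OCc3ccccc3)cc2)cc1)c1c(Cc2ccc(OCc3ccccc3)cc2)c(OC)cc(OCc2ccccc2)c1Cc1ccc(OCc2ccccc2)cc1
A4 | alternative 1 | 2-{3-(benzyloxy)-2,6-bis[4-(benzyloxy)benzyl]-5-methoxyphenyl}-5-[4-(benzyloxy)benzyl]benzofuran | COc1cc(OCc2ccccc2)c(Cc2ccc(OCc3ccccc3)cc2)c(-c2cc3cc(Cc4ccc(OCc5ccccc5)cc4)ccc3o2)c1Cc1ccc(OCc2ccccc2)cc1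
A5 | alternative 2 | 1-{4-(benzyloxy)-3-[2-(3-(benzyloxy)-5-methoxy-2,6-di(prop-2-ynoyl)phenyl)ethyl]phenyl}prop-2-yn-1-one | COc1cc(OCc2ccccc2)c(C(=O)C#C)c(CCc2cc(C(=O)C#C)ccc2OCc2ccccc2)c1C(=O)C#C
A6 | alternative 2 | (E)-1-methoxy-3-(trimethylsilyloxy)buta-1,3-diene (Danishefsky's diene) | CO/C=C/C(=C)O[Si](C)(C)C
A7 | alternative 2 | {4-(benzyloxy)-3-[2-(3-(benzyloxy)-2,6-bis(4-hydroxybenzoyl)-5-methoxyphenyl)ethyl]phenyl}(4-hydroxyphenyl)methanone | COc1cc(OCc2ccccc2)c(C(=O)c2ccc(O)cc2)c(CCc2cc(C(=O)c3ccc(O)cc3)ccc2OCc2ccccc2)c1C(=O)c1ccc(O)cc1
A8 | alternative 3 | 4-(benzyloxy)-3-[2-(3-(benzyloxy)-5-methoxy-2,6-bis{[(methoxycarbonyl)oxy]methyl}phenyl)ethyl]benzyl methyl carbonate | COc1cc(OCc2ccccc2)c(COC(=O)OC)c(CCc2cc(COC(=O)OC)ccc2OCc2ccccc2)c1COC(=O)OC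
A9 | alternative 3 | 4-(benzyloxy)phenylboronic acid | OB(O)c1ccc(OCc2ccccc2)cc1
A10 | alternative 3 | 1-(benzyloxy)-4-[4-(benzyloxy)benzyl]-2-(2-{3-(benzyloxy)-2,6-bis[4-(benzyloxy)benzyl]-5-methoxyphenyl}ethyl)benzene | COc1cc(OCc2ccccc2)c(Cc2ccc(OCc3ccccc3)cc2)c(CCc2cc(Cc3ccc(OCc4ccccc4)cc3)ccc2OCc2ccccc2)c1Cc1ccc(OCc2ccccc2)cc1
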